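# Total synthesis proposal for CNP0216308.0 (compound 18)

Conventions used throughout. Ring A is the 2,4,6-trihydroxyphenoxy ring (C1 to C6, ether oxygen on C1). Ring B is the central ring (C1' to C6', oxygen to ring A on C1', oxygen to ring C on C5'). Ring C is the 3,4,5-trihydroxyphenoxy ring (C1'' to C6''). Ar = 3,4-dimethoxy-5-(3,4,5-trimethoxyphenoxy)phenyl, that is, rings B and C fully methylated and attached through C1'.

## Analysis of the target

Compound 18 (C18H14O10) is a linear triaryl bis-ether of the fuhalol family of phlorotannins. It has three benzene rings joined only through two ether oxygens, eight free phenolic hydroxyls, no stereocentre and no ring other than the arenes. Ring A is a phloroglucinol ring (OH on C2, C4, C6; H on C3, C5) whose C1 carries the ether oxygen to C1'. Ring B has OH on C3' and C4' and the second ether oxygen on C5', and that oxygen ends at C1'' of the pyrogallol ring C (OH on C3'', C4'', C5'').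

The hard bond is O–C1. C1 lies between the oxygenated carbons C2 and C6 in the most electron-rich ring, so ring A is a poor electrophile for substitution or metal insertion. Used as a phenol, it is a shielded and easily oxidised nucleophile. The other ether, O–C5', has one ortho neighbour and ends at an unhindered carbon of ring C, so it is ordinary. The catechol of ring B and the pyrogallol of ring C are oxidised by air, quickly in base, so the hydroxyls must be released last under acidic, non-oxidising conditions.

The route exploits one feature of ring A. C1(OAr)–C2(OH) is an aryloxyketene unit ArO–CH=C=O, and C3(H)–C4(O) and C5(H)–C6(O) are two head-to-tail HC≡C–O units. Ring A is therefore the formal (2+2+2) adduct of one ketene and two ynol ethers, and it is mirror-symmetric about its C1–C4 axis once all oxygens are free.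

## Retrosynthetic reasoning

**18 from 17.** Only seven O–alkyl bonds (five methyl, two ethyl) are cut. All oxidisable hydroxyls are pushed to the last step, and one boron Lewis acid removes both kinds of alkyl group. The two diaryl ether bonds offer no sp3 carbon at which cleavage could start. The methoxy groups arrive with 1 and 2 and the ethoxy groups with 9, so no step is spent on protection.

**17 from 12 and 9 (key disconnection).** Ring A itself is taken apart, not the ether beside it. Cutting C2–C3 and C4–C5 removes C3–C4 as one molecule of ynol ether 9. It contracts the remainder (C1, C2, C5, C6) to the four-membered ring of cyclobutenone 12. The hindered O–C1 bond then no longer has to be made as an aryl–oxygen bond, because the arene grows around an oxygen that is already in place. The forward reaction has to open 12 to vinylketene 13, take up 9 in the right orientation, and close and aromatise the six-membered ring.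

**12 from 8 and 9.** The bonds C1–C6 and C2–C5 of the four-membered ring are cut in a retro-(2+2). This gives aryloxyketene 11 and a second molecule of 9. Ketene 11 comes from acid 8 through acid chloride 10. The cut follows the polarity of the partners, so the ethoxy group falls on C6 next to the aryloxy carbon C1.

**8 from 5 and 6.** The O–C1 bond is cut at the stage where C1 is still a CH2 group. The most hindered bond of 18 is thus formed as an SN2 alkylation of the only free hydroxyl of 5 at a primary carbon of 6.

**5 from 3.** The C1'–O bond is traced back to a C1'–CHO bond through an aryl migration to peracid oxygen. The formyl group is a robust placeholder for the oxygen during the coupling and comes ready-made with 1.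

**3 from 1 and 2.** The O–C5' bond is cut on the ring B side. Here the textbook copper coupling is the right tool. The phenol 2 is unhindered, the bromide 1 has one ortho substituent, and both rings are purchasable with all their oxygens correctly placed.

## Alternatives that were turned down

**Alternative 1:** This is the textbook route. Both aryl–oxygen bonds are cut and three intact permethylated rings are joined by two copper-catalysed Ullmann couplings. The forward key step couples 2,4,6-trimethoxyphenol A1 with 5-bromo-1,2-dimethoxy-3-(3,4,5-trimethoxyphenoxy)benzene A2. This gives 1,3,5-trimethoxy-2-[3,4-dimethoxy-5-(3,4,5-trimethoxyphenoxy)phenoxy]benzene A3, which is then demethylated.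
- The oxygen of A1 is shielded by two ortho methoxy groups, which slows binding to copper and reductive elimination.
- A1 is among the most oxidisable phenols, and a hot basic copper medium invites its oxidation to a quinone.
- A2 is not purchasable. Ring B would need two coupling sites of graded reactivity, which costs several extra steps, and A1 has to be made as well.
- Each coupling forms one bond only, and the whole risk falls on the most hindered bond, made late between the two largest fragments.

**Alternative 2:** Ring A is again built around the preformed oxygen, but by the polyketide logic of its presumed biosynthesis, cutting C1–C2 only. Phenol 5 would be alkylated to 4-methoxy-6-[(ArO)methyl]-2H-pyran-2-one A4. Alkoxide would open the lactone to methyl (E)-6-(ArO)-3-methoxy-5-oxohex-2-enoate A5. An intramolecular Claisen condensation of C6 onto the ester carbon would then give 2-(ArO)-5-methoxybenzene-1,3-diol A6.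
- The route is short and attractive, but the mechanism argues against it.
- Base first removes the doubly activated C4 proton of A5, and the resulting dienolate is conjugated with the ester and deactivates it.
- The carbon that must attack (C6) is only singly activated.
- Reclosure through oxygen to A4 is the faster and reversible path.
- The carbocyclisation would need forcing basic conditions on an α-aryloxy ketone.

**Alternative 3:** The central ring B is built by a Moore-type ring expansion, cutting C1'–C2' and C3'–C4'. The precursor is 4-(1-ethoxyethenyl)-4-hydroxy-3-(3,4,5-trimethoxyphenoxy)cyclobut-2-en-1-one A7, the adduct of a lithiated enol ether and an aryl semisquarate. It would open thermally and close to 2-ethoxy-6-(3,4,5-trimethoxyphenoxy)benzene-1,4-diol A8.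
- The ring construction places the ring C ether correctly, but that is the easy ether, which one coupling of two purchasable rings already delivers.
- This rearrangement always delivers the oxygen on C1' as a free hydroxyl, so the hard bond to ring A is left unsolved.
- The two hydroxyls of A8 must then be told apart.
- The aryl semisquarate costs several steps from a squarate diester.

Key step: step 5

Assumption: 1, 2, 6 and 9 (9 as its solution in hexanes) are taken as purchasable. The target has no stereocentre, so 12, 14 and 16 are handled as racemates.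

## Route

Step 1
Reactants: 1 3-bromo-4,5-dimethoxybenzaldehyde; 2 3,4,5-trimethoxyphenol
Product: 3 3,4-dimethoxy-5-(3,4,5-trimethoxyphenoxy)benzaldehyde
Conditions: CuI (10 mol %), N,N-dimethylglycine hydrochloride (30 mol %), Cs2CO3 (2 equiv), 1,4-dioxane, 100 °C, Ar
Reagents that add atoms: none
Why: Ullmann-type diaryl ether synthesis under copper and amino acid catalysis; the phenol 2 is unhindered, the bromide 1 has a single ortho substituent, and its non-enolisable formyl group tolerates carbonate base.

Step 2
Reactants: 3 3,4-dimethoxy-5-(3,4,5-trimethoxyphenoxy)benzaldehyde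
Product: 5 3,4-dimethoxy-5-(3,4,5-trimethoxyphenoxy)phenol, via aryl formate 4 (not isolated)
Conditions: mCPBA (1.3 equiv), CH2Cl2, 0 °C to rt; aq. NaHCO3 wash; then K2CO3 (cat.), MeOH, rt
Reagents that add atoms: 3-chloroperoxybenzoic acid (mCPBA), O=C(OO)c1cccc(Cl)c1
Why: Baeyer–Villiger oxidation; in the Criegee adduct the electron-rich aryl group with its para methoxy donor migrates in preference to hydride, and mild methanolysis of 4 frees the hydroxyl on C1' without touching any aryl ether.

Step 3
Reactants: 5 3,4-dimethoxy-5-(3,4,5-trimethoxyphenoxy)phenol; 6 ethyl bromoacetate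
Product: 8 2-(ArO)acetic acid, via ethyl ester 7 (not isolated)
Conditions: K2CO3 (2 equiv), acetone, reflux; filter, concentrate; then NaOH (3 equiv), THF–H2O, rt; then 1 M HCl
Reagents that add atoms: sodium hydroxide, [Na+].[OH-]
Why: Williamson ether synthesis followed by saponification; the bond that becomes the hindered O–C1 bond of ring A is made by SN2 at a primary α-bromo ester, and 5 has only one acidic hydroxyl.

Step 4
Reactants: 8 2-(ArO)acetic acid; 9 ethoxyacetylene
Product: 12 rac-4-(ArO)-3-ethoxycyclobut-2-en-1-one, via acid chloride 10 (not isolated), via aryloxyketene 11 (not isolated)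
Conditions: 1-chloro-N,N,2-trimethylprop-1-en-1-amine (1.1 equiv), CH2Cl2, 0 °C to rt; then added over 4 h to 9 (3 equiv) and Et3N (1.5 equiv), CH2Cl2, 0 °C to rt
Reagents that add atoms: none
Why: The α-chloroenamine gives 10 under neutral conditions, free of HCl and of acylating species that could attack the electron-rich ring B, and dehydrochlorination gives 11, which slow addition keeps dilute. The known (2+2) cycloaddition of ketenes with alkoxyacetylenes joins the nucleophilic terminal alkyne carbon to the ketene carbonyl carbon, so ethoxy ends on C3 and aryloxy on C4. The new stereocentre C4 is racemic and is erased in step 5.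

Step 5
Reactants: 12 rac-4-(ArO)-3-ethoxycyclobut-2-en-1-one; 9 ethoxyacetylene
Product: 17 2-(ArO)-3,5-diethoxyphenol, via vinylketene 13 (not isolated), via alkenylcyclobutenone 14 (not isolated), via dienylketene 15 (not isolated), via cyclohexadienone 16 (not isolated)
Conditions: 9 (4 equiv), toluene (0.1 M), sealed tube, Ar, 80 °C, then 110 °C
Reagents that add atoms: none
Why: Danheiser benzannulation, the thermal union of a cyclobutenone and an alkoxyacetylene through four pericyclic events. (1) Conrotatory four-electron opening of 12, in which the donor aryloxy group on C4 turns outward, gives vinylketene 13 reversibly. (2) The ketene C=C bond of 13 adds 9 in a (2+2) sense, the nucleophilic terminal alkyne carbon bonding to the electrophilic ketene carbonyl carbon, to give 14; these are the new bonds C2–C3 and C4–C5 of ring A. (3) 14 opens reversibly and only the isomer with the alkenyl group turned inward, dienylketene 15, is drained: ring A closes by a disrotatory six-electron electrocyclisation between the ketene carbon (C2) and the aryloxy-bearing terminus (C1) to give 16, and tautomerisation to phenol 17 makes the cascade irreversible. The closest known reaction type is the benzannulation of 3-alkoxy- and 4-substituted cyclobutenones, themselves made from ketenes and ynol ethers, with a second ynol ether to give 5-alkoxyresorcinol derivatives. No stereocentre is set: the centres of 12, 14 and 16 are racemic and vanish on aromatisation. The selectivity needed is the orientation of 9, secured by the matched polarity of ketene and ynol ether; a leak through direct (4+2) addition would merely exchange the free hydroxyl and one ethoxy group on ring A, a difference that step 6 erases because ring A is symmetric about C1–C4. Excess 9 and moderate dilution favour capture of 13 by the alkyne over capture by the phenol formed, and rings B and C carry only aryl ethers that are inert at these temperatures.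

Step 6
Reactants: 17 2-(ArO)-3,5-diethoxyphenol
Product: 18 2-[3,4-dihydroxy-5-(3,4,5-trihydroxyphenoxy)phenoxy]benzene-1,3,5-triol (target)
Conditions: BBr3 (16 equiv), CH2Cl2, −78 °C to rt, Ar; ice–water; EtOAc extraction; Sephadex LH-20, degassed MeOH
Reagents that add atoms: none
Why: Lewis acid dealkylation of aryl alkyl ethers; bromide attacks the methyl and ethyl carbons of the boron-complexed ethers, whereas the two diaryl ether oxygens carry no sp3 carbon and stay intact. The acidic, non-oxidising medium suits the catechol and pyrogallol units that are set free.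

## Compound list

1 | 3-bromo-4,5-dimethoxybenzaldehyde | COc1cc(C=O)cc(Br)c1OC | starting material
2 | 3,4,5-trimethoxyphenol | COc1cc(O)cc(OC)c1OC | starting material
3 | 3,4-dimethoxy-5-(3,4,5-trimethoxyphenoxy)benzaldehyde | COc1cc(C=O)cc(Oc2cc(OC)c(OC)c(OC)c2)c1OC | intermediate
4 | 3,4-dimethoxy-5-(3,4,5-trimethoxyphenoxy)phenyl formate | COc1cc(OC=O)cc(Oc2cc(OC)c(OC)c(OC)c2)c1OC | intermediate
5 | 3,4-dimethoxy-5-(3,4,5-trimethoxyphenoxy)phenol | COc1cc(O)cc(Oc2cc(OC)c(OC)c(OC)c2)c1OC | intermediate
6 | ethyl bromoacetate | CCOC(=O)CBr | starting material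
7 | ethyl 2-[3,4-dimethoxy-5-(3,4,5-trimethoxyphenoxy)phenoxy]acetate | CCOC(=O)COc1cc(OC)c(OC)c(Oc2cc(OC)c(OC)c(OC)c2)c1 | intermediate
8 | 2-[3,4-dimethoxy-5-(3,4,5-trimethoxyphenoxy)phenoxy]acetic acid | OC(=O)COc1cc(OC)c(OC)c(Oc2cc(OC)c(OC)c(OC)c2)c1 | intermediate
9 | ethoxyacetylene (ethoxyethyne) | C#COCC | starting material
10 | 2-[3,4-dimethoxy-5-(3,4,5-trimethoxyphenoxy)phenoxy]acetyl chloride | ClC(=O)COc1cc(OC)c(OC)c(Oc2cc(OC)c(OC)c(OC)c2)c1 | intermediate
11 | 2-[3,4-dimethoxy-5-(3,4,5-trimethoxyphenoxy)phenoxy]ethen-1-one (aryloxyketene) | O=C=COc1cc(OC)c(OC)c(Oc2cc(OC)c(OC)c(OC)c2)c1 | intermediate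
12 | rac-4-[3,4-dimethoxy-5-(3,4,5-trimethoxyphenoxy)phenoxy]-3-ethoxycyclobut-2-en-1-one | CCOC1=CC(=O)C1Oc1cc(OC)c(OC)c(Oc2cc(OC)c(OC)c(OC)c2)c1 | intermediate
13 | (Z)-4-(ArO)-3-ethoxybuta-1,3-dien-1-one (aryloxy group trans to the ketenyl carbon) | O=C=C/C(OCC)=C/Oc1cc(OC)c(OC)c(Oc2cc(OC)c(OC)c(OC)c2)c1 | intermediate
14 | rac-4-[(Z)-2-(ArO)-1-ethoxyethenyl]-3-ethoxycyclobut-2-en-1-one | O=C1C=C(OCC)C1/C(OCC)=C/Oc1cc(OC)c(OC)c(Oc2cc(OC)c(OC)c(OC)c2)c1 | intermediate
15 | (3E,5Z)-6-(ArO)-3,5-diethoxyhexa-1,3,5-trien-1-one | O=C=C/C(OCC)=C\C(OCC)=C\Oc1cc(OC)c(OC)c(Oc2cc(OC)c(OC)c(OC)c2)c1 | intermediate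
16 | rac-6-(ArO)-3,5-diethoxycyclohexa-2,4-dien-1-one | O=C1C=C(OCC)C=C(OCC)C1Oc1cc(OC)c(OC)c(Oc2cc(OC)c(OC)c(OC)c2)c1 | intermediate
17 | 2-[3,4-dimethoxy-5-(3,4,5-trimethoxyphenoxy)phenoxy]-3,5-diethoxyphenol | CCOc1cc(O)c(Oc2cc(OC)c(OC)c(Oc3cc(OC)c(OC)c(OC)c3)c2)c(OCC)c1 | intermediate
18 | 2-[3,4-dihydroxy-5-(3,4,5-trihydroxyphenoxy)phenoxy]benzene-1,3,5-triol | Oc1cc(O)c(Oc2cc(O)c(O)c(Oc3cc(O)c(O)c(O)c3)c2)c(O)c1 | target

## Step count and risk

Total step count: 6.

Longest linear sequence: 6 (1 → 3 → 5 → 8 → 12 → 17 → 18).

**Step 5 (key step).**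
- What may go wrong: the transient ketenes may be captured by the phenol that accumulates, giving aryl ester formation instead of ring growth.
- A retro-ene fragmentation of 9 above about 100 °C may deplete the alkyne and release ketene that acylates the product.
- The opening of the second four-membered ring may be slow, so the cascade stalls before aromatisation.
- These risks arise because 13 carries two donor oxygens and is a less electrophilic ketene than the usual substrates, while 9 is thermally fragile.
- Fallback: the ring construction is given up and the O–C1 bond is made on an intact ring by known chemistry, setting out from 5. Copper-catalysed coupling (CuI, picolinic acid, K3PO4, DMSO, 100 °C) with purchasable 4-bromo-3,5-dimethoxybenzaldehyde, whose para formyl group activates the doubly flanked C–Br bond, should give 4-(ArO)-3,5-dimethoxybenzaldehyde F1. Baeyer–Villiger oxidation with mCPBA leads to 4-(ArO)-3,5-dimethoxyphenyl formate F2, and methanolysis gives 4-(ArO)-3,5-dimethoxyphenol F3. BBr3 then cleaves its seven methyl ethers, so the fallback comes back to the route at 18.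

**Step 4.**
- What may go wrong: ketene 11 may dimerise if its concentration rises.
- Acid chloride 10 may acylate the very electron-rich ring B intramolecularly in a Friedel–Crafts sense before the base reaches it.
- The vinylogous ester of 12 may hydrolyse during chromatography.
- Fallback: the four-membered ring is bypassed, setting out from 5. Alkylation with ethyl (E)-4-bromo-3-ethoxybut-2-enoate (K2CO3, acetone) should give ethyl (E)-4-(ArO)-3-ethoxybut-2-enoate F4. Saponification (LiOH, THF–H2O) gives (E)-4-(ArO)-3-ethoxybut-2-enoic acid F5, and the α-chloroenamine of step 4 gives (E)-4-(ArO)-3-ethoxybut-2-enoyl chloride F6. A 1,4-dehydrochlorination with Et3N in the presence of 9 releases the vinylketene directly, so the fallback comes back to the route at 13, inside the cascade of step 5.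

**Step 1.**
- What may go wrong: turnover at the ortho-methoxy bromide may be slow, reductive debromination may compete, and the electron-rich phenoxide of 2 may degrade oxidatively in the hot basic copper medium.
- Fallback: the roles of the two rings are reversed and the reaction changes to an oxidative coupling at room temperature, setting out from 1. Miyaura borylation (B2pin2, PdCl2(dppf), KOAc, dioxane, 80 °C) should give 3,4-dimethoxy-5-(4,4,5,5-tetramethyl-1,3,2-dioxaborolan-2-yl)benzaldehyde F7. Oxidation with NaBO3·4H2O (THF–H2O, rt) gives 3-hydroxy-4,5-dimethoxybenzaldehyde F8. Chan–Lam coupling of F8 with purchasable (3,4,5-trimethoxyphenyl)boronic acid (Cu(OAc)2, pyridine, 4 Å sieves, CH2Cl2, air, rt) comes back to the route at 3.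

**Step 6.**
- What may go wrong: the seven ethers may be cleaved incompletely, because boron chelates formed early shield the remaining alkoxy groups.
- The free catechol and pyrogallol units may be oxidised by air during aqueous work-up and chromatography.
- Fallback: the free phenol is captured and released instead of being isolated directly, setting out from 17. The crude product of the BBr3 treatment is acetylated at once (Ac2O, pyridine, rt) to 2-[3,4-diacetoxy-5-(3,4,5-triacetoxyphenoxy)phenoxy]benzene-1,3,5-triyl triacetate F9. This compound is stable to air and can be separated on silica from partly dealkylated material. Acid-catalysed methanolysis (HCl from AcCl in degassed MeOH, Ar) leaves only volatile by-products and comes back to the route at 18.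

## Further compounds

F1 | step 5 | 4-[3,4-dimethoxy-5-(3,4,5-trimethoxyphenoxy)phenoxy]-3,5-dimethoxybenzaldehyde | O=Cc1cc(OC)c(Oc2cc(OC)c(OC)c(Oc3cc(OC)c(OC)c(OC)c3)c2)c(OC)c1
F2 | step 5 | 4-[3,4-dimethoxy-5-(3,4,5-trimethoxyphenoxy)phenoxy]-3,5-dimethoxyphenyl formate | O=COc1cc(OC)c(Oc2cc(OC)c(OC)c(Oc3cc(OC)c(OC)c(OC)c3)c2)c(OC)c1
F3 | step 5 | 4-[3,4-dimethoxy-5-(3,4,5-trimethoxyphenoxy)phenoxy]-3,5-dimethoxyphenol | Oc1cc(OC)c(Oc2cc(OC)c(OC)c(Oc3cc(OC)c(OC)c(OC)c3)c2)c(OC)c1
F4 | step 4 | ethyl (E)-4-[3,4-dimethoxy-5-(3,4,5-trimethoxyphenoxy)phenoxy]-3-ethoxybut-2-enoate | CCOC(=O)/C=C(/OCC)COc1cc(OC)c(OC)c(Oc2cc(OC)c(OC)c(OC)c2)c1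
F5 | step 4 | (E)-4-[3,4-dimethoxy-5-(3,4,5-trimethoxyphenoxy)phenoxy]-3-ethoxybut-2-enoic acid | OC(=O)/C=C(/OCC)COc1cc(OC)c(OC)c(Oc2cc(OC)c(OC)c(OC)c2)c1
F6 | step 4 | (E)-4-[3,4-dimethoxy-5-(3,4,5-trimethoxyphenoxy)phenoxy]-3-ethoxybut-2-enoyl chloride | ClC(=O)/C=C(/OCC)COc1cc(OC)c(OC)c(Oc2cc(OC)c(OC)c(OC)c2)c1
F7 | step 1 | 3,4-dimethoxy-5-(4,4,5,5-tetramethyl-1,3,2-dioxaborolan-2-yl)benzaldehyde | O=Cc1cc(OC)c(OC)c(B2OC(C)(C)C(C)(C)O2)c1
F8 | step 1 | 3-hydroxy-4,5-dimethoxybenzaldehyde | O=Cc1cc(O)c(OC)c(OC)c1
F9 | step 6 | 2-[3,4-diacetoxy-5-(3,4,5-triacetoxyphenoxy)phenoxy]benzene-1,3,5-triyl triacetate | CC(=O)Oc1cc(OC(C)=O)c(Oc2cc(OC(C)=O)c(OC(C)=O)c(Oc3cc(OC(C)=O)c(OC(C)=O)c(OC(C)=O)c3)c2)c(OC(C)=O)c1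
A1 | alternative 1 | 2,4,6-trimethoxyphenol | COc1cc(OC)c(O)c(OC)c1
A2 | alternative 1 | 5-bromo-1,2-dimethoxy-3-(3,4,5-trimethoxyphenoxy)benzene | Brc1cc(OC)c(OC)c(Oc2cc(OC)c(OC)c(OC)c2)c1
A3 | alternative 1 | 1,3,5-trimethoxy-2-[3,4-dimethoxy-5-(3,4,5-trimethoxyphenoxy)phenoxy]benzene | COc1cc(OC)c(Oc2cc(OC)c(OC)c(Oc3cc(OC)c(OC)c(OC)c3)c2)c(OC)c1
A4 | alternative 2 | 4-methoxy-6-{[3,4-dimethoxy-5-(3,4,5-trimethoxyphenoxy)phenoxy]methyl}-2H-pyran-2-one | COC1=CC(=O)OC(COc2cc(OC)c(OC)c(Oc3cc(OC)c(OC)c(OC)c3)c2)=C1
A5 | alternative 2 | methyl (E)-6-[3,4-dimethoxy-5-(3,4,5-trimethoxyphenoxy)phenoxy]-3-methoxy-5-oxohex-2-enoate | COC(=O)/C=C(OC)\CC(=O)COc1cc(OC)c(OC)c(Oc2cc(OC)c(OC)c(OC)c2)c1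
A6 | alternative 2 | 2-[3,4-dimethoxy-5-(3,4,5-trimethoxyphenoxy)phenoxy]-5-methoxybenzene-1,3-diol | COc1cc(O)c(Oc2cc(OC)c(OC)c(Oc3cc(OC)c(OC)c(OC)c3)c2)c(O)c1
A7 | alternative 3 | 4-(1-ethoxyethenyl)-4-hydroxy-3-(3,4,5-trimethoxyphenoxy)cyclobut-2-en-1-one (racemic) | C=C(OCC)C1(O)C(Oc2cc(OC)c(OC)c(OC)c2)=CC1=O
A8 | alternative 3 | 2-ethoxy-6-(3,4,5-trimethoxyphenoxy)benzene-1,4-diol | CCOc1cc(O)cc(Oc2cc(OC)c(OC)c(OC)c2)c1O
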